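**Strategy.** The route rests on recognising C4 of the upper unit's pyran ring (ring C) as an aldehyde carbon at the focus of two phloroglucinol-type rings: its own ring A (C4a) and ring A of the middle unit (C8), with the C3 oxygen next door to steer the C4 configuration. An acyclic aryl ether aldehyde carrying C2 and C3 of the upper unit is united with a preformed (4β→6) dimer in one acid-mediated double Friedel–Crafts operation: the tethered ring A closes the O1–C2–C3–C4–C4a–C8a ring, and the resulting C4 cation is captured by C8 of the dimer anti to the C3 ether, forming the interflavan bond and the C4 stereocentre.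

Key step: step 12

Remark: the target is read as epicatechin-(4β→8)-epicatechin-(4β→6)-epicatechin. Unit U is the upper unit whose ring C is built de novo, unit M the middle unit, unit L the lower unit with the C4 methylene; flavan numbering is used throughout.
Remark: the C4 configuration of ether 5 and of the non-isolated alcohol 19 is immaterial, because C4 ionises in the event that follows.
Assumption: compounds 1, 9, 10, 12 and 16 are purchased.

Step 1
Reactants: 1 (−)-epicatechin
Product: 2 5,7,3',4'-tetra-O-benzyl-(−)-epicatechin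
Conditions: BnBr (4.4 equiv), K2CO3, DMF, 0 °C → rt
Reagents that add atoms: benzyl bromide, BrCc1ccccc1
Why: Williamson etherification under weak base should benzylate the four phenols and leave the much less acidic secondary 3-OH and both stereocentres untouched.

Step 2
Reactants: 2 5,7,3',4'-tetra-O-benzyl-(−)-epicatechin
Product: 3 8-chloro-5,7,3',4'-tetra-O-benzyl-(−)-epicatechin
Conditions: NCS (1.05 equiv), DMF, 0 °C → rt
Reagents that add atoms: N-chlorosuccinimide, ClN1C(=O)CCC1=O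
Why: Electrophilic aromatic chlorination of ring A should go to C8, the more accessible of its two free positions, which leaves C6 as the only nucleophilic carbon of the future unit L.

Step 3
Reactants: 2 5,7,3',4'-tetra-O-benzyl-(−)-epicatechin
Product: 4 8-bromo-5,7,3',4'-tetra-O-benzyl-(−)-epicatechin
Conditions: NBS (1.0 equiv), CH2Cl2, −78 °C → rt
Reagents that add atoms: N-bromosuccinimide, BrN1C(=O)CCC1=O
Why: Electrophilic aromatic bromination at C8 installs a removable cap that keeps the future unit M from acting as a nucleophile during dimer formation.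

Step 4
Reactants: 4 8-bromo-5,7,3',4'-tetra-O-benzyl-(−)-epicatechin
Product: 5 8-bromo-5,7,3',4'-tetra-O-benzyl-4β-(2-ethoxyethoxy)-(−)-epicatechin
Conditions: DDQ (2 equiv), 2-ethoxyethanol (5 equiv), CH2Cl2, rt
Reagents that add atoms: 2-ethoxyethanol, CCOCCO
Why: Benzylic oxidation with DDQ abstracts hydride from C4 to give the 5,7-dialkoxy-stabilised cation, which the alcohol should trap trans to the 3-OH.

Step 5
Reactants: 5 8-bromo-5,7,3',4'-tetra-O-benzyl-4β-(2-ethoxyethoxy)-(−)-epicatechin, 3 8-chloro-5,7,3',4'-tetra-O-benzyl-(−)-epicatechin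
Product: 6 8-bromo-5,7,3',4'-tetra-O-benzylepicatechin-(4β→6)-8-chloro-5,7,3',4'-tetra-O-benzylepicatechin
Conditions: 3 (3 equiv), Me3SiOTf (0.3 equiv), 4 Å MS, CH2Cl2, −78 → −40 °C
Reagents that add atoms: none
Why: Friedel–Crafts interflavan coupling, in which the C4 cation from 5 is attacked by C6 of 3 (C8 is blocked by chlorine) anti to the pseudoaxial 3-OH to set the 4β configuration, while the C8 bromine of the donor and the excess of 3 suppress self-condensation.

Step 6
Reactants: 6 8-bromo-5,7,3',4'-tetra-O-benzylepicatechin-(4β→6)-8-chloro-5,7,3',4'-tetra-O-benzylepicatechin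
Product: 8 5,7,3',4'-tetra-O-benzylepicatechin-(4β→6)-8-chloro-5,7,3',4'-tetra-O-benzylepicatechin, via unit-M C8-lithio trilithium salt 7 (not isolated)
Conditions: n-BuLi (3.3 equiv), THF, −78 °C; then H2O
Reagents that add atoms: none
Why: Bromine–lithium exchange is far faster than chlorine–lithium exchange, so after deprotonation of both hydroxyls only C8 of unit M should be metallated and then protonated, which frees it as the nucleophilic site for step 12.

Step 7
Reactants: 9 (S)-4-benzyloxazolidin-2-one, 10 (benzyloxy)acetyl chloride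
Product: 11 (S)-4-benzyl-3-[(benzyloxy)acetyl]oxazolidin-2-one
Conditions: n-BuLi, THF, −78 °C; then 10, −78 → 0 °C
Reagents that add atoms: none
Why: N-acylation of the lithiated oxazolidinone with the acid chloride is a standard way to load the chiral auxiliary.

Step 8
Reactants: 11 (S)-4-benzyl-3-[(benzyloxy)acetyl]oxazolidin-2-one, 12 3,4-bis(benzyloxy)benzaldehyde
Product: 14 (S)-4-benzyl-3-[(2S,3R)-2-(benzyloxy)-3-[3,4-bis(benzyloxy)phenyl]-3-hydroxypropanoyl]oxazolidin-2-one, via Z dibutylboron enolate 13 (not isolated)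
Conditions: n-Bu2BOTf, Et3N, CH2Cl2, −78 → 0 °C; 12, −78 → 0 °C; then H2O2, pH 7 buffer, MeOH, 0 °C
Reagents that add atoms: none
Why: Evans syn-aldol reaction, in which the Z boron enolate reacts through a chair Zimmerman–Traxler transition state on the face away from the auxiliary benzyl group and so sets the syn (2S,3R) pair that becomes C3 and C2 of unit U.

Step 9
Reactants: 14 (S)-4-benzyl-3-[(2S,3R)-2-(benzyloxy)-3-[3,4-bis(benzyloxy)phenyl]-3-hydroxypropanoyl]oxazolidin-2-one
Product: 15 (2S,3R)-2-(benzyloxy)-3-[3,4-bis(benzyloxy)phenyl]-3-hydroxy-N-methoxy-N-methylpropanamide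
Conditions: MeNHOMe·HCl, AlMe3, CH2Cl2, −20 → 0 °C; aq. potassium sodium tartrate
Reagents that add atoms: N,O-dimethylhydroxylamine hydrochloride, CNOC.Cl
Why: Weinreb transamidation by the aluminium amide, assisted by the free β-hydroxyl, should remove the auxiliary without touching either stereocentre.

Step 10
Reactants: 15 (2S,3R)-2-(benzyloxy)-3-[3,4-bis(benzyloxy)phenyl]-3-hydroxy-N-methoxy-N-methylpropanamide, 16 3,5-bis(benzyloxy)phenylboronic acid
Product: 17 (2S,3R)-2-(benzyloxy)-3-[3,4-bis(benzyloxy)phenyl]-3-[3,5-bis(benzyloxy)phenoxy]-N-methoxy-N-methylpropanamide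
Conditions: 16 (3 equiv), Cu(OAc)2 (0.2 equiv), DMAP (0.4 equiv), 4 Å MS, O2 (1 atm), CH2Cl2, rt
Reagents that add atoms: none
Why: Chan–Lam oxidative copper-catalysed O-arylation of the secondary alcohol runs near neutral at room temperature and does not break the carbinol C–O bond, so C2 keeps its configuration and retro-aldol or β-elimination should be avoided.

Step 11
Reactants: 17 (2S,3R)-2-(benzyloxy)-3-[3,4-bis(benzyloxy)phenyl]-3-[3,5-bis(benzyloxy)phenoxy]-N-methoxy-N-methylpropanamide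
Product: 18 (2S,3R)-2-(benzyloxy)-3-[3,4-bis(benzyloxy)phenyl]-3-[3,5-bis(benzyloxy)phenoxy]propanal
Conditions: i-Bu2AlH (1.5 equiv), THF, −78 °C; aq. potassium sodium tartrate
Reagents that add atoms: none
Why: Hydride addition to the Weinreb amide stops at the chelated tetrahedral intermediate, which releases the aldehyde only on work-up; the crude aldehyde is used at once to avoid α-epimerisation and β-elimination of the aryloxide.

Step 12
Reactants: 18 (2S,3R)-2-(benzyloxy)-3-[3,4-bis(benzyloxy)phenyl]-3-[3,5-bis(benzyloxy)phenoxy]propanal, 8 5,7,3',4'-tetra-O-benzylepicatechin-(4β→6)-8-chloro-5,7,3',4'-tetra-O-benzylepicatechin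
Product: 20 3,5,7,3',4'-penta-O-benzylepicatechin-(4β→8)-5,7,3',4'-tetra-O-benzylepicatechin-(4β→6)-8-chloro-5,7,3',4'-tetra-O-benzylepicatechin, via penta-O-benzyl flavan-4-ol 19 (not isolated)
Conditions: 8 (2.5 equiv), BF3·OEt2 (0.5 equiv), 4 Å MS, CH2Cl2, −78 → −30 °C, slow addition of 18
Reagents that add atoms: none
Why: This is a cascade double Friedel–Crafts reaction at an aldehyde carbon (hydroxyalkylation, then alkylation), whose second half is the established flavan-4-yl cation/flavan coupling: the BF3-activated aldehyde C4 is attacked by the ortho carbon of the tethered 3,5-bis(benzyloxy)phenyl ether (6-exo-trig, C4–C4a bond) to give flavan-4-ol 19, which ionises to the 5,7-dialkoxy-stabilised C4 cation. This cation should be captured by C8 of unit M of 8, the most nucleophilic free aromatic carbon of the dimer, because C8 of unit L is blocked by chlorine and C6 of unit M is flanked by two benzyloxy groups. The new C4 stereocentre is controlled by the adjacent C3: in the half-chair cation, with the C2 aryl pseudoequatorial and the C3 benzyloxy pseudoaxial, the nucleophile enters anti to the C3 substituent to give the 3,4-trans (4β) product, and both C4 epimers of 19 converge on this one cation. The step needs cyclisation before any intermolecular reaction, which the six-membered tether and slow addition of 18 into excess 8 should secure, and single arylation, which the recoverable excess of 8 should secure. If the dimer attacks the aldehyde first, the resulting carbinol ionises and cyclises to the same product, so both orders of events lead to 20.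

Step 13
Reactants: 20 3,5,7,3',4'-penta-O-benzylepicatechin-(4β→8)-5,7,3',4'-tetra-O-benzylepicatechin-(4β→6)-8-chloro-5,7,3',4'-tetra-O-benzylepicatechin
Product: 21 epicatechin-(4β→8)-epicatechin-(4β→6)-epicatechin
Conditions: H2 (1 atm), Pd(OH)2/C, NaOAc, THF/MeOH/H2O, rt
Reagents that add atoms: none
Why: Hydrogenolysis should cleave all thirteen benzyl ethers and, with acetate as acid scavenger, the aryl C–Cl bond, without touching any stereocentre or the acid-labile interflavan bonds.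

**Compound list**

1 | (−)-epicatechin, (2R,3R)-2-(3,4-dihydroxyphenyl)chromane-3,5,7-triol | Oc1cc(O)c2c(c1)O[C@H](c1ccc(O)c(O)c1)[C@H](O)C2 | starting material
2 | 5,7,3',4'-tetra-O-benzyl-(−)-epicatechin, (2R,3R)-5,7-bis(benzyloxy)-2-[3,4-bis(benzyloxy)phenyl]chroman-3-ol | c1ccccc1COc1cc(OCc3ccccc3)c2c(c1)O[C@H](c1ccc(OCc3ccccc3)c(OCc3ccccc3)c1)[C@H](O)C2 | intermediate
3 | 8-chloro-5,7,3',4'-tetra-O-benzyl-(−)-epicatechin (2R,3R) | c1ccccc1COc1cc(OCc3ccccc3)c2c(c1Cl)O[C@H](c1ccc(OCc3ccccc3)c(OCc3ccccc3)c1)[C@H](O)C2 | intermediate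
4 | 8-bromo-5,7,3',4'-tetra-O-benzyl-(−)-epicatechin (2R,3R) | c1ccccc1COc1cc(OCc3ccccc3)c2c(c1Br)O[C@H](c1ccc(OCc3ccccc3)c(OCc3ccccc3)c1)[C@H](O)C2 | intermediate
5 | 8-bromo-5,7,3',4'-tetra-O-benzyl-4β-(2-ethoxyethoxy)-(−)-epicatechin (2,3-cis; 4-alkoxy trans to 3-OH) | c1ccccc1COc1cc(OCc3ccccc3)c2c(c1Br)O[C@H](c1ccc(OCc3ccccc3)c(OCc3ccccc3)c1)[C@H](O)[C@H]2OCCOCC | intermediate
6 | 8-bromo-5,7,3',4'-tetra-O-benzylepicatechin-(4β→6)-8-chloro-5,7,3',4'-tetra-O-benzylepicatechin (both units 2R,3R; interflavan bond trans to the 3-OH of unit M) | c1ccccc1COc1cc(OCc3ccccc3)c2c(c1Br)O[C@H](c1ccc(OCc3ccccc3)c(OCc3ccccc3)c1)[C@H](O)[C@H]2c1c(OCc3ccccc3)c(Cl)c2c(c1OCc1ccccc1)C[C@@H](O)[C@@H](c1ccc(OCc3ccccc3)c(OCc3ccccc3)c1)O2 | intermediate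
7 | trilithium salt of 6 after exchange: C8-lithio unit M, both 3-O-lithium alkoxides | c1ccccc1COc1cc(OCc3ccccc3)c2c(c1[Li])O[C@H](c1ccc(OCc3ccccc3)c(OCc3ccccc3)c1)[C@H](O[Li])[C@H]2c1c(OCc3ccccc3)c(Cl)c2c(c1OCc1ccccc1)C[C@@H](O[Li])[C@@H](c1ccc(OCc3ccccc3)c(OCc3ccccc3)c1)O2 | intermediate (not isolated)
8 | 5,7,3',4'-tetra-O-benzylepicatechin-(4β→6)-8-chloro-5,7,3',4'-tetra-O-benzylepicatechin (C6 and C8 of unit M free) | c1ccccc1COc1cc(OCc3ccccc3)c2c(c1)O[C@H](c1ccc(OCc3ccccc3)c(OCc3ccccc3)c1)[C@H](O)[C@H]2c1c(OCc3ccccc3)c(Cl)c2c(c1OCc1ccccc1)C[C@@H](O)[C@@H](c1ccc(OCc3ccccc3)c(OCc3ccccc3)c1)O2 | intermediate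
9 | (S)-4-benzyloxazolidin-2-one | O=C1N[C@@H](Cc2ccccc2)CO1 | starting material
10 | (benzyloxy)acetyl chloride | ClC(=O)COCc1ccccc1 | starting material
11 | (S)-4-benzyl-3-[(benzyloxy)acetyl]oxazolidin-2-one | O=C(COCc1ccccc1)N1[C@@H](Cc2ccccc2)COC1=O | intermediate
12 | 3,4-bis(benzyloxy)benzaldehyde | O=Cc1ccc(OCc2ccccc2)c(OCc2ccccc2)c1 | starting material
13 | Z dibutylboron enolate of 11 | CCCCB(CCCC)O/C(=C\OCc1ccccc1)N1[C@@H](Cc2ccccc2)COC1=O | intermediate (not isolated)
14 | (S)-4-benzyl-3-[(2S,3R)-2-(benzyloxy)-3-[3,4-bis(benzyloxy)phenyl]-3-hydroxypropanoyl]oxazolidin-2-one | O[C@H](c1ccc(OCc2ccccc2)c(OCc2ccccc2)c1)[C@H](OCc1ccccc1)C(=O)N1[C@@H](Cc2ccccc2)COC1=O | intermediate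
15 | (2S,3R)-2-(benzyloxy)-3-[3,4-bis(benzyloxy)phenyl]-3-hydroxy-N-methoxy-N-methylpropanamide | O[C@H](c1ccc(OCc2ccccc2)c(OCc2ccccc2)c1)[C@H](OCc1ccccc1)C(=O)N(C)OC | intermediate
16 | 3,5-bis(benzyloxy)phenylboronic acid | OB(O)c1cc(OCc2ccccc2)cc(OCc2ccccc2)c1 | starting material
17 | (2S,3R)-2-(benzyloxy)-3-[3,4-bis(benzyloxy)phenyl]-3-[3,5-bis(benzyloxy)phenoxy]-N-methoxy-N-methylpropanamide | c1ccccc1COc1cc(OCc2ccccc2)cc(c1)O[C@H](c1ccc(OCc2ccccc2)c(OCc2ccccc2)c1)[C@H](OCc1ccccc1)C(=O)N(C)OC | intermediate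
18 | (2S,3R)-2-(benzyloxy)-3-[3,4-bis(benzyloxy)phenyl]-3-[3,5-bis(benzyloxy)phenoxy]propanal | c1ccccc1COc1cc(OCc2ccccc2)cc(c1)O[C@H](c1ccc(OCc2ccccc2)c(OCc2ccccc2)c1)[C@H](OCc1ccccc1)C=O | intermediate
19 | 3,5,7-tris(benzyloxy)-2-[3,4-bis(benzyloxy)phenyl]chroman-4-ol, C2 and C3 as in epicatechin (2,3-cis), both C4 epimers | c1ccccc1COc1cc(OCc3ccccc3)c2c(c1)O[C@H](c1ccc(OCc3ccccc3)c(OCc3ccccc3)c1)[C@H](OCc1ccccc1)C2O | intermediate (not isolated)
20 | 3,5,7,3',4'-penta-O-benzylepicatechin-(4β→8)-5,7,3',4'-tetra-O-benzylepicatechin-(4β→6)-8-chloro-5,7,3',4'-tetra-O-benzylepicatechin | c1ccccc1COc1cc(OCc3ccccc3)c2c(c1)O[C@H](c1ccc(OCc3ccccc3)c(OCc3ccccc3)c1)[C@H](OCc1ccccc1)[C@H]2c1c(OCc3ccccc3)cc(OCc3ccccc3)c2c1O[C@H](c1ccc(OCc3ccccc3)c(OCc3ccccc3)c1)[C@H](O)[C@H]2c1c(OCc3ccccc3)c(Cl)c2c(c1OCc1ccccc1)C[C@@H](O)[C@@H](c1ccc(OCc3ccccc3)c(OCc3ccccc3)c1)O2 | intermediate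
21 | epicatechin-(4β→8)-epicatechin-(4β→6)-epicatechin (CNP0178679.3) | Oc1cc(O)c2c(c1)O[C@H](c1ccc(O)c(O)c1)[C@H](O)[C@H]2c1c(O)cc(O)c2c1O[C@H](c1ccc(O)c(O)c1)[C@H](O)[C@H]2c1c(O)cc2c(c1O)C[C@@H](O)[C@@H](c1ccc(O)c(O)c1)O2 | target

**Step count and risks**

Total step count: 13. Longest linear sequence: 7 steps (1 → 3 → 4 → 5 → 6 → 12 → 13; the branch 7 → 8 → 9 → 10 → 11 → 12 → 13 is of equal length).

Most likely to fail, step 12: the cyclised C4 cation may be arylated by ring A of a second molecule of 18 or by unit U of the product (oligomerisation), may be attacked by C6 instead of C8 of unit M, or may lose H3 to a flav-3-ene. The fallback separates ring closure from fragment union; it sets out from 18 and returns at 20. Aldehyde 18 is cyclised alone with camphorsulfonic acid (cat.) in CH2Cl2 containing 2-ethoxyethanol, so that the cyclised C4 cation is trapped by the alcohol as the isolable donor 3,5,7,3',4'-penta-O-benzyl-4β-(2-ethoxyethoxy)flavan F1. F1 is then coupled with excess dimer 8 under Me3SiOTf (cat.) in CH2Cl2 at −78 °C, the standard flavan-4-yl ether/flavan Friedel–Crafts coupling, to give 20.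

Second, step 10: oxidative coupling at the hindered secondary benzylic hydroxyl may be slow, so that protodeboronation and homocoupling of the boronic acid outrun ether formation. The fallback arylates a base-stable, carbonyl-free substrate with an aryl halide; it sets out from 14 and returns at 18. Imide 14 is reduced with LiBH4 (THF, MeOH, 0 °C) to (1R,2R)-2-(benzyloxy)-1-[3,4-bis(benzyloxy)phenyl]propane-1,3-diol F2. The primary hydroxyl is silylated with i-Pr3SiCl and imidazole to the silyl ether F3. The secondary alcohol is arylated in an Ullmann-type etherification with 1,3-bis(benzyloxy)-5-iodobenzene (CuI, 3,4,7,8-tetramethyl-1,10-phenanthroline, Cs2CO3, toluene, 110 °C), with retention at the carbinol carbon, to aryl ether F4. Bu4NF frees the primary alcohol (2R,3R)-2-(benzyloxy)-3-[3,4-bis(benzyloxy)phenyl]-3-[3,5-bis(benzyloxy)phenoxy]propan-1-ol F5, and Dess–Martin periodinane oxidises it to 18.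

Third, step 13: reduction of the electron-rich aryl C–Cl bond may stall while the benzyl ethers are cleaved, or insufficiently buffered HCl may cleave interflavan bonds. The fallback removes chlorine first under homogeneous catalysis; it sets out from 20 and returns at 21. Compound 20 is hydrodechlorinated by transfer hydrogenation (Pd(OAc)2, 2-dicyclohexylphosphino-2',4',6'-triisopropylbiphenyl, HCO2Na, DMF, 80 °C) to the chlorine-free trideca-O-benzyl trimer F6, which is then debenzylated with H2 over Pd(OH)2/C in THF/MeOH/H2O to give 21.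

**Further compounds**

F1 | step 12 | 3,5,7,3',4'-penta-O-benzyl-4β-(2-ethoxyethoxy)flavan, C2 and C3 as in epicatechin, 4-alkoxy trans to 3-OBn | c1ccccc1COc1cc(OCc3ccccc3)c2c(c1)O[C@H](c1ccc(OCc3ccccc3)c(OCc3ccccc3)c1)[C@H](OCc1ccccc1)[C@H]2OCCOCC
F2 | step 10 | (1R,2R)-2-(benzyloxy)-1-[3,4-bis(benzyloxy)phenyl]propane-1,3-diol | O[C@H](c1ccc(OCc2ccccc2)c(OCc2ccccc2)c1)[C@H](OCc1ccccc1)CO
F3 | step 10 | (1R,2R)-2-(benzyloxy)-1-[3,4-bis(benzyloxy)phenyl]-3-[(triisopropylsilyl)oxy]propan-1-ol | O[C@H](c1ccc(OCc2ccccc2)c(OCc2ccccc2)c1)[C@H](OCc1ccccc1)CO[Si](C(C)C)(C(C)C)C(C)C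
F4 | step 10 | triisopropylsilyl ether of (2R,3R)-2-(benzyloxy)-3-[3,4-bis(benzyloxy)phenyl]-3-[3,5-bis(benzyloxy)phenoxy]propan-1-ol | c1ccccc1COc1cc(OCc2ccccc2)cc(c1)O[C@H](c1ccc(OCc2ccccc2)c(OCc2ccccc2)c1)[C@H](OCc1ccccc1)CO[Si](C(C)C)(C(C)C)C(C)C
F5 | step 10 | (2R,3R)-2-(benzyloxy)-3-[3,4-bis(benzyloxy)phenyl]-3-[3,5-bis(benzyloxy)phenoxy]propan-1-ol | c1ccccc1COc1cc(OCc2ccccc2)cc(c1)O[C@H](c1ccc(OCc2ccccc2)c(OCc2ccccc2)c1)[C@H](OCc1ccccc1)CO
F6 | step 13 | 3,5,7,3',4'-penta-O-benzylepicatechin-(4β→8)-5,7,3',4'-tetra-O-benzylepicatechin-(4β→6)-5,7,3',4'-tetra-O-benzylepicatechin | c1ccccc1COc1cc(OCc3ccccc3)c2c(c1)O[C@H](c1ccc(OCc3ccccc3)c(OCc3ccccc3)c1)[C@H](OCc1ccccc1)[C@H]2c1c(OCc3ccccc3)cc(OCc3ccccc3)c2c1O[C@H](c1ccc(OCc3ccccc3)c(OCc3ccccc3)c1)[C@H](O)[C@H]2c1c(OCc3ccccc3)cc2c(c1OCc1ccccc1)C[C@@H](O)[C@@H](c1ccc(OCc3ccccc3)c(OCc3ccccc3)c1)O2
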